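## The problem

- The target (19) is a (2S)-flavanone. Ring C (chroman-4-one) is fused to a phloroglucinol-type ring A, ring B (2,4-dihydroxy-5-methoxyphenyl) sits at C2, and a (2R)-lavandulyl chain, C1''H2–C2''H[C3''(CH3)=CH2]–CH2CH=C(CH3)2, sits at C8.
- Ring A carries three oxygens with different fates (O1 in ring C, 5-OH, 7-OCH3), but its cheap precursors are symmetric. C8 must be told from C6 and O1 from O5; once 5-OH is free, 6- and 8-substituted flavanones can interconvert through the chalcone.
- The stereocentres C2 and C2'' are five bonds apart (C2–O1–C8a–C8–C1''–C2''). Neither can control the other, so each needs its own reagent control.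
- C2'' is a tertiary all-carbon centre with no heteroatom or carbonyl next to it in the target. It has to be made while a handle is still present and must survive removal of that handle.
- C2 is a benzylic ether carbon β to the ketone. It epimerises by retro-oxa-Michael opening in base, and in acid too because ring B is electron-rich, so it should be set late and under mild conditions.
- The isopropenyl and prenyl double bonds exclude hydrogenolysis, Friedel–Crafts acylation and strong acids. Acid would also add a free ortho phenol across the isopropenyl group to give a 2,2-dimethylchroman.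
- Enabling feature: C1''H2 on C8 is ortho to C8a–O1, so C8=C1'' with C8a=O is an o-quinone methide. In addition, O1, C8a, C8, C1'', C2'' and C3'' can be closed into a six-membered lactone (3,4-dihydrocoumarin) in which C2'' is C3 and the isopropenyl carbon C3'' is the lactone carbonyl.

## Retrosynthesis

**19 ⇒ 18 ⇒ 12 + 17 (cut C2–C1').** After removal of three methoxymethyl ethers (18), the C2–C1' bond is cut to chromone 12 and arylboronic acid 17. The neighbouring cut, O1–C2 (chalcone closure), forms C2 reversibly and would give both C2 epimers next to the fixed C2'' centre. Chromone 12 is flat in ring C and has only C2''. The forward reaction must be a catalyst-controlled conjugate arylation that ignores the remote C2'' and runs cold enough that 18 does not ring-open.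

**12 ⇒ 10 (cut O1–C2 and C2–C3).** The chromone is the acetophenone 10 plus one carbon. Closure is unambiguous only if the oxygen that becomes O1 is a free phenol and the one that becomes O5 is blocked. That is exactly the state in which the plan below leaves ring A.

**10 ⇒ 9 ⇒ 7 (isopropenyl from a lactone carbonyl).** The isopropenyl group is traced to methyl ketone 9 and then to the carbonyl of dihydrocoumarin 7. The O1–C3'' bond of 7 is not in the target. It holds C3'' at the acid oxidation level, where asymmetric catalysis can reach C2'', and it ties up the future O1 while the future O5 is protected. The forward steps (amide formation, methyl addition, methylenation) must spare the aryl ketone and the C2''–H.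

**7 ⇒ 6 ⇒ 2 + 4 (key disconnection: cut C1''–C2'' and O1–C3'').** Lactone 6 is opened to o-quinone methide 5, released from sulfone 2, and the enolate of acyl imidazole 4. Cutting C8–C1'' instead would need a preformed chiral lavandulyl electrophile. Here both partners are achiral, and one catalytic step makes the chain bond, the C2'' centre and the O1/O5 distinction. The forward reaction needs facial control on the enolate and C–C bond formation ahead of O-acylation.

**2 ⇒ 1; 4 ⇒ 3; 17 ⇒ 15 ⇒ 14 ⇒ 13.** Sulfone 2 comes from the symmetric acetophenone 1 by sulfonylmethylation; C3 and C5 of 1 are equivalent, so there is no regiochemical question. Acyl imidazole 4 comes from acid 3. Boronic acid 17 comes from 4-methoxyresorcinol 13 by protection (14), bromination at the doubly activated position (15) and lithiation–borylation.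

## Roads not taken

**Alternative 1:** Cut C8–C1'' and O1–C2 (the most obvious plan). The mono-protected acetophenone A2 is C-alkylated as its phenoxide with lavandulyl bromide A1 to give 10, followed by Claisen–Schmidt condensation and chalcone closure.
- A1 must be made enantiopure first, by auxiliary alkylation, reduction and bromination with stoichiometric chirality. By the change in CIP priorities the (2''R) centre of 19 maps onto (S)-lavandulol, not the (R)-enantiomer found in lavender oil.
- A1 is a β-branched primary halide, so C- versus O-alkylation and ortho versus para attack on A2 are hard to control.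
- The chalcone closure gives no control at C2.
- The chosen plan makes C2'' catalytically from achiral pieces and sets C2 by a separate catalyst.

**Alternative 2:** Cut C8–C1'' by a para-Claisen–Cope shift. The 5-O-prenyl chromone A3 rearranges to the 8-prenyl chromone A4. Allylic oxidation gives the (E)-allylic alcohol A5, and a Johnson–Claisen rearrangement gives ester A6, which is then extended to the prenyl arm.
- The regiochemistry at C8 is clean, but A5 is a primary allylic alcohol with no stereochemical information, so C2'' is formed racemic.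
- The ester → aldehyde → isopropylidene sequence must be run beside the chromone carbonyl, and the chain takes about six steps.
- The chosen plan reaches the same carbon skeleton in fewer steps with C2'' controlled.

**Alternative 3:** Cut C1''–C2'' by direct lavandulylation. The o-quinone methide 5 is trapped at the γ-carbon of allylsilane A7 (Hosomi–Sakurai type), giving the racemic lavandulyl acetophenone A8 in one step.
- This is the shortest chain construction, but the open transition state places the new stereocentre on the nucleophile, far from any catalyst binding site on the unsubstituted methide carbon, so C2'' is uncontrolled.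
- A7 needs its own synthesis.
- In A8 the two phenols are not distinguished, so chromone closure would give 6- and 8-isomers.
- The lactone route solves both the stereocentre and the phenol distinction in the same step.

Key step: step 3

Assumption: the sense of induction of the two chiral catalysts (steps 3 and 11) is assigned by analogy with their usual models; both are available in either enantiomeric form and the antipode is used if a model reaction shows the opposite sense. Compounds 1, 3 and 13 are taken as catalogue chemicals.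

## Steps

Step 1
Reactants: 1 1-(2,6-dihydroxy-4-methoxyphenyl)ethan-1-one
Product: 2 1-{2,6-dihydroxy-4-methoxy-3-[(4-methylbenzenesulfonyl)methyl]phenyl}ethan-1-one
Conditions: (CH2O)n (1.0 equiv), TolSO2Na, HCO2H/H2O, 25 °C
Reagents that add atoms: formaldehyde (from paraformaldehyde), C=O; sodium 4-methylbenzenesulfinate, Cc1ccc(cc1)S(=O)[O-].[Na+]
Why: Mannich-type three-component sulfonylmethylation: the acid-generated hydroxymethyl/benzyl cation at the activated ring position is captured by sulfinate at sulfur; C3 and C5 of 1 are equivalent, so only one mono-product can form, and one equivalent of formaldehyde in acid limits a second substitution.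

Step 2
Reactants: 3 5-methylhex-4-enoic acid
Product: 4 1-(1H-imidazol-1-yl)-5-methylhex-4-en-1-one
Conditions: CDI, CH2Cl2, 25 °C
Reagents that add atoms: 1,1'-carbonyldiimidazole, O=C(n1ccnc1)n1ccnc1
Why: Standard acid activation through the mixed anhydride to the acyl imidazole with loss of CO2; the trisubstituted alkene is inert.

Step 3
Reactants: 2 1-{2,6-dihydroxy-4-methoxy-3-[(4-methylbenzenesulfonyl)methyl]phenyl}ethan-1-one; 4 1-(1H-imidazol-1-yl)-5-methylhex-4-en-1-one
Product: 6 (3R)-8-acetyl-7-hydroxy-5-methoxy-3-(3-methylbut-2-en-1-yl)-3,4-dihydro-2H-1-benzopyran-2-one, via o-quinone methide 5 (not isolated)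
Conditions: 4 (1.5 equiv), (5aS,10bR)-2-(2,4,6-trimethylphenyl)-5a,10b-dihydro-4H,6H-indeno[2,1-b][1,2,4]triazolo[4,3-d][1,4]oxazin-2-ium tetrafluoroborate (15 mol%), Cs2CO3, 4 Å MS, THF, -20 to 0 °C
Reagents that add atoms: none
Why: Cs2CO3 deprotonates the phenol next to the sulfonylmethyl group (the future O1) and the phenoxide expels sulfinate to give o-quinone methide 5, while the triazolylidene is acylated by 4 and the acyl azolium is deprotonated to the (Z)-azolium enolate. The enolate α-carbon adds to the methide carbon (C1''–C2'' bond) in an inverse-electron-demand oxa-[4+2] sense driven by rearomatisation of ring A, and the phenoxide then displaces the carbene from the acyl azolium (6-exo-trig acyl substitution, O1–C3'' bond), which closes the six-membered lactone and turns the catalyst over. The closest known reaction type is the carbene-catalysed formal [4+2] annulation of azolium enolates with in situ generated o-quinone methides to 3-substituted 3,4-dihydrocoumarins. The only new stereocentre, C3 of the lactone (C2'' of the target), is set by the catalyst: the aminoindanol backbone and the N-aryl group block one face of the enolate, and the (5aS,10bR) salt is expected to give (3R). The step needs C-alkylation ahead of O-acylation of the phenols, favoured by the soft enolate carbon and by reversible acyl transfer under carbene catalysis, and it needs capture of 5 by the enolate rather than by a second molecule of 2, favoured by slow release of 5 at low temperature and an excess of 4. The product must keep its configuration; its C3–H carries an alkyl, not an aryl, group and should not be removed by carbonate below 0 °C. Lactonisation can only use the oxygen ortho to the new CH2 group, because the other phenol is para to it and hydrogen-bonded to the acetyl group, so the annulation also tells the future O1 (lactone oxygen) from the future O5 (free phenol).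

Step 4
Reactants: 6 (3R)-8-acetyl-7-hydroxy-5-methoxy-3-(3-methylbut-2-en-1-yl)-3,4-dihydro-2H-1-benzopyran-2-one
Product: 7 (3R)-8-acetyl-5-methoxy-7-(methoxymethoxy)-3-(3-methylbut-2-en-1-yl)-3,4-dihydro-2H-1-benzopyran-2-one
Conditions: MOMCl, iPr2NEt, CH2Cl2, 0 to 25 °C
Reagents that add atoms: chloromethyl methyl ether, COCCl
Why: O-alkylation of the only free phenol (the future O5) while the future O1 is locked in the lactone; the amine base is too weak to enolise the 3-alkyl lactone, so C3 should keep its configuration.

Step 5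
Reactants: 7 (3R)-8-acetyl-5-methoxy-7-(methoxymethoxy)-3-(3-methylbut-2-en-1-yl)-3,4-dihydro-2H-1-benzopyran-2-one
Product: 9 (3R)-3-{[3-acetyl-2-hydroxy-6-methoxy-4-(methoxymethoxy)phenyl]methyl}-6-methylhept-5-en-2-one, via Weinreb amide 8 (not isolated)
Conditions: MeNH(OMe)·HCl, iPrMgCl, THF, -20 °C; then MeMgBr, -20 to 0 °C; aq NH4Cl
Reagents that add atoms: methylmagnesium bromide, C[Mg]Br (CH3 of 9); N,O-dimethylhydroxylamine hydrochloride, CNOC.Cl (amide nitrogen of 8 only)
Why: The magnesium amide opens the activated aryl lactone to N-methoxy-N-methylamide 8 and frees the future O1 as its magnesium phenoxide; the Grignard adds once because the chelated tetrahedral intermediate holds until work-up. The aryl ketone, flanked by two ortho oxygens and conjugated to the phenoxide, should be enolised at most and not attacked at this temperature. Ketone 9 may sit partly as its cyclic hemiketal with the free phenol.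

Step 6
Reactants: 9 (3R)-3-{[3-acetyl-2-hydroxy-6-methoxy-4-(methoxymethoxy)phenyl]methyl}-6-methylhept-5-en-2-one
Product: 10 1-{2-hydroxy-4-methoxy-6-(methoxymethoxy)-3-[(2R)-5-methyl-2-(prop-1-en-2-yl)hex-4-en-1-yl]phenyl}ethan-1-one
Conditions: Ph3PCH3Br, KOtBu, THF, 0 °C
Reagents that add atoms: methyltriphenylphosphonium bromide, C[P+](c1ccccc1)(c1ccccc1)c1ccccc1.[Br-]
Why: Wittig methylenation of the aliphatic methyl ketone completes the lavandulyl chain; the first equivalent of ylide forms the phenoxide, which makes the di-ortho-substituted aryl ketone a vinylogous carboxylate that should not react at 0 °C. Kinetic deprotonation of 9 by the ylide should occur at CH3, not at the hindered C2''–H, and once the carbonyl is gone C2'' is no longer epimerisable.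

Step 7
Reactants: 10 1-{2-hydroxy-4-methoxy-6-(methoxymethoxy)-3-[(2R)-5-methyl-2-(prop-1-en-2-yl)hex-4-en-1-yl]phenyl}ethan-1-one
Product: 12 7-methoxy-5-(methoxymethoxy)-8-[(2R)-5-methyl-2-(prop-1-en-2-yl)hex-4-en-1-yl]-4H-1-benzopyran-4-one, via enaminone 11 (not isolated)
Conditions: Me2NCH(OMe)2, toluene, 90 °C; then AcOH, 60 °C
Reagents that add atoms: N,N-dimethylformamide dimethyl acetal, COC(OC)N(C)C
Why: Condensation at the acetyl CH3 gives enaminone 11, and mild acid triggers 6-endo addition–elimination by the one free phenol with loss of dimethylamine. Because the other ortho oxygen is a methoxymethyl ether, only the 8-substituted chromone can form.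

Step 8
Reactants: 13 4-methoxybenzene-1,3-diol
Product: 14 1-methoxy-2,4-bis(methoxymethoxy)benzene
Conditions: MOMCl, iPr2NEt, CH2Cl2, 0 to 25 °C
Reagents that add atoms: chloromethyl methyl ether, COCCl
Why: Routine double O-alkylation of two unhindered phenols.

Step 9
Reactants: 14 1-methoxy-2,4-bis(methoxymethoxy)benzene
Product: 15 1-bromo-5-methoxy-2,4-bis(methoxymethoxy)benzene
Conditions: NBS, MeCN, 0 °C
Reagents that add atoms: N-bromosuccinimide, O=C1CCC(=O)N1Br
Why: Electrophilic bromination goes to the position ortho to one methoxymethoxy group and para to the other; the site between the two acetal ethers is equally activated but hindered, and the site next to OCH3 has only one donor.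

Step 10
Reactants: 15 1-bromo-5-methoxy-2,4-bis(methoxymethoxy)benzene
Product: 17 [5-methoxy-2,4-bis(methoxymethoxy)phenyl]boronic acid, via aryllithium 16 (not isolated)
Conditions: n-BuLi, THF, -78 °C; B(OiPr)3; aq NH4Cl
Reagents that add atoms: triisopropyl borate, CC(C)OB(OC(C)C)OC(C)C; water, O (n-butyllithium, [Li]CCCC, supplies Li of 16 only)
Why: Bromine–lithium exchange is faster than ortho-lithiation at -78 °C, and borate quench with buffered hydrolysis gives the boronic acid with the acetal ethers intact.

Step 11
Reactants: 12 7-methoxy-5-(methoxymethoxy)-8-[(2R)-5-methyl-2-(prop-1-en-2-yl)hex-4-en-1-yl]-4H-1-benzopyran-4-one; 17 [5-methoxy-2,4-bis(methoxymethoxy)phenyl]boronic acid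
Product: 18 (2S)-7-methoxy-2-[5-methoxy-2,4-bis(methoxymethoxy)phenyl]-5-(methoxymethoxy)-8-[(2R)-5-methyl-2-(prop-1-en-2-yl)hex-4-en-1-yl]-2,3-dihydro-4H-1-benzopyran-4-one
Conditions: [RhCl(C2H4)2]2 (2.5 mol%), (S)-2,2'-bis[bis(3,4,5-trifluorophenyl)phosphino]-6,6'-dimethoxy-1,1'-biphenyl (5.5 mol%), KOH (aq, 20 mol%), 17 (3 equiv), toluene/H2O, 25 °C
Reagents that add atoms: none
Why: Hayashi–Miyaura-type asymmetric 1,4-addition: the aryl–rhodium species adds across C2=C3 of the chromone and the rhodium enolate is protonated by water. The electron-poor bisphosphine allows room temperature, which should keep 18 from retro-oxa-Michael opening and from a second 1,2-addition. C2 is set by the ligand alone, since C2'' is six atoms away; the (S)-ligand is expected to give (2S). The unactivated chain alkenes do not insert.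

Step 12
Reactants: 18 (2S)-7-methoxy-2-[5-methoxy-2,4-bis(methoxymethoxy)phenyl]-5-(methoxymethoxy)-8-[(2R)-5-methyl-2-(prop-1-en-2-yl)hex-4-en-1-yl]-2,3-dihydro-4H-1-benzopyran-4-one
Product: 19 (2S)-2-(2,4-dihydroxy-5-methoxyphenyl)-5-hydroxy-7-methoxy-8-[(2R)-5-methyl-2-(prop-1-en-2-yl)hex-4-en-1-yl]-2,3-dihydro-4H-1-benzopyran-4-one
Conditions: HCl (3 M aq), MeOH, 40 °C
Reagents that add atoms: none
Why: Acid methanolysis of the three acetal ethers, the peri one first. In 19 no free phenol is ortho to the lavandulyl chain (C7 bears OCH3, C8a is O1), so acid-induced chroman formation is not possible, and the mild temperature should limit ring opening at C2.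

## Compound list

1 | 1-(2,6-dihydroxy-4-methoxyphenyl)ethan-1-one | CC(=O)c1c(O)cc(OC)cc1O | starting material
2 | 1-{2,6-dihydroxy-4-methoxy-3-[(4-methylbenzenesulfonyl)methyl]phenyl}ethan-1-one | CC(=O)c1c(O)cc(OC)c(CS(=O)(=O)c2ccc(C)cc2)c1O | intermediate
3 | 5-methylhex-4-enoic acid | CC(C)=CCCC(=O)O | starting material
4 | 1-(1H-imidazol-1-yl)-5-methylhex-4-en-1-one | CC(C)=CCCC(=O)n1ccnc1 | intermediate
5 | 2-acetyl-3-hydroxy-5-methoxy-6-methylidenecyclohexa-2,4-dien-1-one (o-quinone methide) | CC(=O)C1=C(O)C=C(OC)C(=C)C1=O | intermediate (not isolated)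
6 | (3R)-8-acetyl-7-hydroxy-5-methoxy-3-(3-methylbut-2-en-1-yl)-3,4-dihydro-2H-1-benzopyran-2-one | CC(=O)c1c(O)cc(OC)c2c1OC(=O)[C@H](CC=C(C)C)C2 | intermediate
7 | (3R)-8-acetyl-5-methoxy-7-(methoxymethoxy)-3-(3-methylbut-2-en-1-yl)-3,4-dihydro-2H-1-benzopyran-2-one | CC(=O)c1c(OCOC)cc(OC)c2c1OC(=O)[C@H](CC=C(C)C)C2 | intermediate
8 | (2R)-2-{[3-acetyl-2-hydroxy-6-methoxy-4-(methoxymethoxy)phenyl]methyl}-N-methoxy-N,5-dimethylhex-4-enamide | CON(C)C(=O)[C@H](CC=C(C)C)Cc1c(O)c(C(C)=O)c(OCOC)cc1OC | intermediate (not isolated)
9 | (3R)-3-{[3-acetyl-2-hydroxy-6-methoxy-4-(methoxymethoxy)phenyl]methyl}-6-methylhept-5-en-2-one | CC(=O)[C@H](CC=C(C)C)Cc1c(O)c(C(C)=O)c(OCOC)cc1OC | intermediate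
10 | 1-{2-hydroxy-4-methoxy-6-(methoxymethoxy)-3-[(2R)-5-methyl-2-(prop-1-en-2-yl)hex-4-en-1-yl]phenyl}ethan-1-one | C=C(C)[C@H](CC=C(C)C)Cc1c(O)c(C(C)=O)c(OCOC)cc1OC | intermediate
11 | (2E)-3-(dimethylamino)-1-{2-hydroxy-4-methoxy-6-(methoxymethoxy)-3-[(2R)-5-methyl-2-(prop-1-en-2-yl)hex-4-en-1-yl]phenyl}prop-2-en-1-one | C=C(C)[C@H](CC=C(C)C)Cc1c(O)c(C(=O)/C=C/N(C)C)c(OCOC)cc1OC | intermediate (not isolated)
12 | 7-methoxy-5-(methoxymethoxy)-8-[(2R)-5-methyl-2-(prop-1-en-2-yl)hex-4-en-1-yl]-4H-1-benzopyran-4-one | C=C(C)[C@H](CC=C(C)C)Cc1c(OC)cc(OCOC)c2c1OC=CC2=O | intermediate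
13 | 4-methoxybenzene-1,3-diol | COc1ccc(O)cc1O | starting material
14 | 1-methoxy-2,4-bis(methoxymethoxy)benzene | COCOc1ccc(OC)c(OCOC)c1 | intermediate
15 | 1-bromo-5-methoxy-2,4-bis(methoxymethoxy)benzene | COCOc1cc(OCOC)c(OC)cc1Br | intermediate
16 | [5-methoxy-2,4-bis(methoxymethoxy)phenyl]lithium | [Li]c1cc(OC)c(OCOC)cc1OCOC | intermediate (not isolated)
17 | [5-methoxy-2,4-bis(methoxymethoxy)phenyl]boronic acid | COCOc1cc(OCOC)c(OC)cc1B(O)O | intermediate
18 | (2S)-7-methoxy-2-[5-methoxy-2,4-bis(methoxymethoxy)phenyl]-5-(methoxymethoxy)-8-[(2R)-5-methyl-2-(prop-1-en-2-yl)hex-4-en-1-yl]-2,3-dihydro-4H-1-benzopyran-4-one | C=C(C)[C@H](CC=C(C)C)Cc1c(OC)cc(OCOC)c2c1O[C@H](c1cc(OC)c(OCOC)cc1OCOC)CC2=O | intermediate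
19 | (2S)-2-(2,4-dihydroxy-5-methoxyphenyl)-5-hydroxy-7-methoxy-8-[(2R)-5-methyl-2-(prop-1-en-2-yl)hex-4-en-1-yl]-2,3-dihydro-4H-1-benzopyran-4-one | C=C(C)[C@H](CC=C(C)C)Cc1c(OC)cc(O)c2c1O[C@H](c1cc(OC)c(O)cc1O)CC2=O | target

## Step count and least certain steps

Total: 12 steps. Longest linear sequence: 8 steps (steps 1, 3, 4, 5, 6, 7, 11, 12, from 1).

**Step 3 (key step).** The o-quinone methide may be captured by a second molecule of 2 (diarylmethane formation), or O-acylation of the phenols may outrun C–C bond formation. Facial selectivity may also be poor because the methide carbon is unsubstituted. Fallback: from 2, enamine catalysis replaces the azolium enolate. Compound 2 and 5-methylhex-4-enal react with (S)-2-[diphenyl(trimethylsilyloxy)methyl]pyrrolidine (or its antipode) and NaHCO3 in CH2Cl2 to give the lactol 1-[(3R)-2,7-dihydroxy-5-methoxy-3-(3-methylbut-2-en-1-yl)-3,4-dihydro-2H-1-benzopyran-8-yl]ethan-1-one F1. This is oxidised with Ag2CO3 on Celite in toluene to lactone 6, where the route is rejoined.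

**Step 1.** A second sulfonylmethylation at the remaining ring position, or attack of the benzyl cation on another arene, may erode the yield. Fallback: from 1, aminomethylation with dimethylmethylideneammonium iodide in CH2Cl2 gives the Mannich base 1-{3-[(dimethylamino)methyl]-2,6-dihydroxy-4-methoxyphenyl}ethan-1-one F2. Heating F2 with TolSO2Na in AcOH exchanges the amine for sulfinate through the quinone methide and returns to 2.

**Step 6.** The ylide may also methylenate the aryl ketone, or enolisation of 9 toward C2'' may erode the configuration. Fallback: from 7, the aryl ketone is masked as the chromone before the side-chain ketone exists.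
- Step 5 is stopped after the amidation stage and 8 is isolated.
- Formamide acetal condensation gives the enaminone (2R)-2-({3-[(2E)-3-(dimethylamino)prop-2-enoyl]-2-hydroxy-6-methoxy-4-(methoxymethoxy)phenyl}methyl)-N-methoxy-N,5-dimethylhex-4-enamide F3.
- Acetic acid closes F3 to the chromone amide (2R)-N-methoxy-2-{[7-methoxy-5-(methoxymethoxy)-4-oxo-4H-1-benzopyran-8-yl]methyl}-N,5-dimethylhex-4-enamide F4.
- MeMgBr at -40 °C should add to the amide faster than to the vinylogous-ester carbonyl of the pyranone, giving (3R)-3-{[7-methoxy-5-(methoxymethoxy)-4-oxo-4H-1-benzopyran-8-yl]methyl}-6-methylhept-5-en-2-one F5.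
- Wittig methylenation of F5, with no phenol and no reactive aryl ketone present, gives 12.

**Step 7.** During the acid-induced closure the methoxymethyl ether ortho to the carbonyl may be lost before the ring closes, or the free phenol may add to the isopropenyl group. Fallback: from 10, a base-only sequence. Claisen formylation with HCO2Et and NaH in THF gives the hemiacetal 2-hydroxy-7-methoxy-5-(methoxymethoxy)-8-[(2R)-5-methyl-2-(prop-1-en-2-yl)hex-4-en-1-yl]-2,3-dihydro-4H-1-benzopyran-4-one F6. Dehydration with MsCl and Et3N gives 12.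

**Step 11.** The ortho-substituted, electron-rich boronic acid may transmetalate slowly and protodeboronate, or the facial selectivity may be insufficient. Fallback: from 10 and 15, by known chalcone chemistry.
- Lithiation of 15 (through 16) and quench with N,N-dimethylformamide gives 5-methoxy-2,4-bis(methoxymethoxy)benzaldehyde F7.
- Claisen–Schmidt condensation of F7 with 10 (KOH, EtOH/H2O) gives the chalcone (2E)-1-{2-hydroxy-4-methoxy-6-(methoxymethoxy)-3-[(2R)-5-methyl-2-(prop-1-en-2-yl)hex-4-en-1-yl]phenyl}-3-[5-methoxy-2,4-bis(methoxymethoxy)phenyl]prop-2-en-1-one F8.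
- Closure with NaOAc in EtOH gives 18 together with its C2 epimer, (2R)-7-methoxy-2-[5-methoxy-2,4-bis(methoxymethoxy)phenyl]-5-(methoxymethoxy)-8-[(2R)-5-methyl-2-(prop-1-en-2-yl)hex-4-en-1-yl]-2,3-dihydro-4H-1-benzopyran-4-one F9.
- Asymmetric transfer hydrogenation with RuCl(p-cymene)[(R,R)-TsDPEN] (or its antipode) in HCO2H/Et3N reduces the (2R)-ketone selectively to the cis-alcohol (2R,4R)-7-methoxy-2-[5-methoxy-2,4-bis(methoxymethoxy)phenyl]-5-(methoxymethoxy)-8-[(2R)-5-methyl-2-(prop-1-en-2-yl)hex-4-en-1-yl]-3,4-dihydro-2H-1-benzopyran-4-ol F10. The alcohol is separated from unreacted 18, which rejoins the route at step 12.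

## Further compounds

F1 | step 3 | 1-[(3R)-2,7-dihydroxy-5-methoxy-3-(3-methylbut-2-en-1-yl)-3,4-dihydro-2H-1-benzopyran-8-yl]ethan-1-one | CC(=O)c1c(O)cc(OC)c2c1OC(O)[C@H](CC=C(C)C)C2
F2 | step 1 | 1-{3-[(dimethylamino)methyl]-2,6-dihydroxy-4-methoxyphenyl}ethan-1-one | CC(=O)c1c(O)cc(OC)c(CN(C)C)c1O
F3 | step 6 | (2R)-2-({3-[(2E)-3-(dimethylamino)prop-2-enoyl]-2-hydroxy-6-methoxy-4-(methoxymethoxy)phenyl}methyl)-N-methoxy-N,5-dimethylhex-4-enamide | CON(C)C(=O)[C@H](CC=C(C)C)Cc1c(O)c(C(=O)/C=C/N(C)C)c(OCOC)cc1OC
F4 | step 6 | (2R)-N-methoxy-2-{[7-methoxy-5-(methoxymethoxy)-4-oxo-4H-1-benzopyran-8-yl]methyl}-N,5-dimethylhex-4-enamide | CON(C)C(=O)[C@H](CC=C(C)C)Cc1c(OC)cc(OCOC)c2c1OC=CC2=O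
F5 | step 6 | (3R)-3-{[7-methoxy-5-(methoxymethoxy)-4-oxo-4H-1-benzopyran-8-yl]methyl}-6-methylhept-5-en-2-one | CC(=O)[C@H](CC=C(C)C)Cc1c(OC)cc(OCOC)c2c1OC=CC2=O
F6 | step 7 | 2-hydroxy-7-methoxy-5-(methoxymethoxy)-8-[(2R)-5-methyl-2-(prop-1-en-2-yl)hex-4-en-1-yl]-2,3-dihydro-4H-1-benzopyran-4-one | C=C(C)[C@H](CC=C(C)C)Cc1c(OC)cc(OCOC)c2c1OC(O)CC2=O
F7 | step 11 | 5-methoxy-2,4-bis(methoxymethoxy)benzaldehyde | COCOc1cc(OCOC)c(OC)cc1C=O
F8 | step 11 | (2E)-1-{2-hydroxy-4-methoxy-6-(methoxymethoxy)-3-[(2R)-5-methyl-2-(prop-1-en-2-yl)hex-4-en-1-yl]phenyl}-3-[5-methoxy-2,4-bis(methoxymethoxy)phenyl]prop-2-en-1-one | C=C(C)[C@H](CC=C(C)C)Cc1c(O)c(C(=O)/C=C/c2cc(OC)c(OCOC)cc2OCOC)c(OCOC)cc1OC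
F9 | step 11 | (2R)-7-methoxy-2-[5-methoxy-2,4-bis(methoxymethoxy)phenyl]-5-(methoxymethoxy)-8-[(2R)-5-methyl-2-(prop-1-en-2-yl)hex-4-en-1-yl]-2,3-dihydro-4H-1-benzopyran-4-one | C=C(C)[C@H](CC=C(C)C)Cc1c(OC)cc(OCOC)c2c1O[C@@H](c1cc(OC)c(OCOC)cc1OCOC)CC2=O
F10 | step 11 | (2R,4R)-7-methoxy-2-[5-methoxy-2,4-bis(methoxymethoxy)phenyl]-5-(methoxymethoxy)-8-[(2R)-5-methyl-2-(prop-1-en-2-yl)hex-4-en-1-yl]-3,4-dihydro-2H-1-benzopyran-4-ol | C=C(C)[C@H](CC=C(C)C)Cc1c(OC)cc(OCOC)c2c1O[C@@H](c1cc(OC)c(OCOC)cc1OCOC)C[C@H]2O
A1 | alternative 1 | (2S)-1-bromo-5-methyl-2-(prop-1-en-2-yl)hex-4-ene | C=C(C)[C@H](CC=C(C)C)CBr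
A2 | alternative 1 | 1-[2-hydroxy-4-methoxy-6-(methoxymethoxy)phenyl]ethan-1-one | CC(=O)c1c(O)cc(OC)cc1OCOC
A3 | alternative 2 | 7-methoxy-5-[(3-methylbut-2-en-1-yl)oxy]-4H-1-benzopyran-4-one | CC(C)=CCOc1cc(OC)cc2OC=CC(=O)c12
A4 | alternative 2 | 5-hydroxy-7-methoxy-8-(3-methylbut-2-en-1-yl)-4H-1-benzopyran-4-one | CC(C)=CCc1c(OC)cc(O)c2c1OC=CC2=O
A5 | alternative 2 | 5-hydroxy-8-[(2E)-4-hydroxy-3-methylbut-2-en-1-yl]-7-methoxy-4H-1-benzopyran-4-one | OC/C(C)=C/Cc1c(OC)cc(O)c2c1OC=CC2=O
A6 | alternative 2 | ethyl 3-[(5-hydroxy-7-methoxy-4-oxo-4H-1-benzopyran-8-yl)methyl]-4-methylpent-4-enoate (racemic) | CCOC(=O)CC(Cc1c(OC)cc(O)c2c1OC=CC2=O)C(C)=C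
A7 | alternative 3 | [(2E)-2,6-dimethylhepta-2,5-dien-1-yl]trimethylsilane | C[Si](C)(C)C/C(C)=C/CC=C(C)C
A8 | alternative 3 | 1-{2,6-dihydroxy-4-methoxy-3-[5-methyl-2-(prop-1-en-2-yl)hex-4-en-1-yl]phenyl}ethan-1-one (racemic) | C=C(C)C(CC=C(C)C)Cc1c(O)c(C(C)=O)c(O)cc1OC
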